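Readings and results are calculated with made-up constants; the scatter is artificial.

From 5.00 min on, the readings of alder, the asked flask followed so far, put G at 82.5% of the J charged, and I built my bracket for 80 min on that reading.

| flask | J | X | E | remark | time |
|---|---|---|---|---|---|
| alder | 5.0 × 10⁻⁴ M | 1.8 equiv | 5 mol% | the very flask that is asked about, followed so far |  |
| elm | 5.0 × 10⁻⁴ M | 1.8 equiv | 3.4 mol% | run made earlier |  |
| flask | 5.0 × 10⁻⁴ M | 1.80 equiv | 5 mol% |  | 80 min |

| run | time / min | J / % | Z / % | G / % |
|---|---|---|---|---|
| alder | 1.50 | 12.5 | 16.2 | 71.7 |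
| alder | 5.00 | 0.1 | 17.0 | 82.3 |
| alder | 10.0 | 0 | 14.5 | 81.3 |
| alder | 15.0 | 0.2 | 15.5 | 80.9 |
| alder | 20.0 | 0 | 16.6 | 83.6 |
| alder | 25.0 | 0 | 15.2 | 84.2 |
| alder | 30.0 | 1.4 | 15.9 | 82.8 |
| elm | 8.00 | 0 | 11.7 | 85.5 |
| elm | 15.0 | 1.1 | 12.6 | 87.6 |
| elm | 25.0 | 0 | 12.6 | 88.1 |
| elm | 30.0 | 2.2 | 13.5 | 87.9 |
| elm | 40.0 | 0 | 12.3 | 85.6 |
| elm | 50.0 | 0.4 | 11.8 | 85.3 |
| elm | 60.0 | 0 | 11.4 | 86.8 |

(readings scatter by 1 percentage point)

- a species is counted by the J in it: one G counts as two
- the numbers in the tables scatter by 1 percentage point (one standard deviation)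
- candidate steps: X + E <-> Q; J + Q -> D; D <-> E + Z; X -> L; J + Z -> G
- the reaction counts as stopped when no species that holds the J changes by six tenths of a point or more over the second half of the time

- which holds at 80 min: what has brought the reaction to rest, or that it has not come to rest (X has run out first / no working catalyst is left / all of J has reacted / it is still moving / forward and back rates have come level)
- how much of the J has reacted by 80 min
- how much Z there is at 80 min, in percent of the J charged
- how much G there is at 80 min, in percent of the J charged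
- how much D there is at 80 min, in percent of the J charged

I followed one J. Counted by the J it holds, G takes its share of the charge, so the chance of escaping G is what G leaves: 17.5%, which I called the survivor share (a selectivity, in the usual term). G forms by J + Z → G, and that step needs J. J, the limiting reagent, read 0.1% at 5.00 min in alder, so the fork had closed and the survivors sat as Z or as D. D holds one J per catalyst, and the catalyst was 5 mol% on J. So I put Z in the flask at 80 min between 12.5% and the survivor share, a bracket that carries the scatter of the readings. I tightened that by hand: the alder Z readings ran from 14.5% to 17.0% around 15.8%, and the elm Z readings showed no drift beyond the scatter, with 11.7% at 8.00 min and 11.4% at 60.0 min. I committed to that mean for Z, which left D at 1.70%.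

The forecast said all of J has reacted, with 100% of J reacted, Z 15.3%, G 82.7% and D 2%, on the ground that “neither Z nor G moves afterwards”. Its Z lay inside my bracket, and its Z and D add up to what its G leaves, 17.3%.

At 80 min the flask gave: all of J has reacted, with 100% reacted, Z 16.3%, G 82.1% and D 1.61%. That Z lay inside my bracket too.

    X + E ⇌ Q (K = 2500 M⁻¹, k = 1600 M⁻¹ s⁻¹)
    J + Q → D (k = 1400 M⁻¹ s⁻¹)
    D ⇌ E + Z (K = 7.90 × 10⁻⁵ M, k = 1.40 s⁻¹)
    X → L (k = 5.20 × 10⁻⁵ s⁻¹)
    J + Z → G (k = 160 M⁻¹ s⁻¹)

The survivor share of the flask came to 17.9%, which is its Z plus its D, 17.9%. The hit on Z by J kept that share small: the run without J + Z → G ends at Z 96.1% against 16.3%. The neighbour flask with 3.10 equiv of X ended with G 77.9%, a survivor share of 22.1%, which put its Z between 17.1% and that share, and its Z stood at 20.7% with D 1.39%.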